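## Structural features

The target is a flavone: benzene ring A is fused to the 4-pyranone ring C (O1, C2, C3, C4, C4a, C8a), and the pentasubstituted benzene ring B is joined to C2 through the single bond C2–C1'. Ring A carries a hydroxyl at C5, peri to the C4 carbonyl and hydrogen-bonded to it, and a methoxy group at C7; C6 and C8 are unsubstituted. Ring B carries four contiguous oxygens: methoxy at C2', C3' and C5' and a free hydroxyl at C4', so that only C6' bears hydrogen. There is no stereocentre, so the problem is one of regiochemistry and of telling six oxygen functions apart (two free phenols among four methyl ethers). The fragile points are the electron-rich 4'-phenol (oxidation), ring C toward hydroxide or alkoxide at C2, and the aryl methyl ethers toward strong Lewis acids. The real difficulty is to reach the 5-OH/7-OMe pattern without statistical alkylation of a phloroglucinol, and to place the 2'-oxygen of ring B next to the ring junction. The key step uses the 1,3-relationship of the C5 and C7 oxygens with C–H at C6 and C8. C7 with its methoxy group, C8, C8a and C4a are already present in a 2-pyranone fused across C4a–C8a; C5 and C6 arrive as the two carbons of an ynol ether, and the lactone unit C5(=O)–O6 leaves as CO2.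

## Logic of the disconnections

17 from 16. The bonds cut are the O–alkyl bonds of the ethyl group on O5 and of the benzyl group on O4'. Both phenols stay masked until the end because they are the only acidic and oxidation-prone groups. The gain is that every earlier intermediate is a neutral polyether. The forward step must cleave the carbonyl-chelated ether and the benzyl ether and leave four methyl ethers alone.

16 from 13 and 14. The bonds cut are C4a–C5 and C6–C7, with a C5(=O)–O6 bridge put back between C4a and C7. The cut is made here because ring A has oxygen exactly where the oxygen-bearing carbon of 14 and the methoxy-bearing C7 of 13 would place it. Ring A is thereby reduced to a two-carbon unit and a fused lactone, and O5 and O7 emerge already different (ethyl and methyl). The forward step must deliver the ethoxy carbon to C4a and not to C7, and 13 must be free of acidic hydrogen and of water.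

13 from 12. The bond cut is O7–CH3. This leads back to the enol of a cyclic anhydride, which is a diacid derivative. The forward step must alkylate at O7 and not at O5, O4 or C8.

12 from 7 and 9 (through 10 and 11). The bonds cut are C4–C4a and O1–C2. Ring C is then the union of a three-carbon ynoyl unit and the enolised keto-anhydride, so the molecule falls into two halves of similar size. The forward step must acylate on carbon, only once, and close 6-endo.

9 from 8. The bond cut is the anhydride C–O bond; the forward step is a dehydration that must avoid decarboxylation of the β-keto diacid.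

7 from 5 (through 6), and 5 from 4. The bond cut is the one between the alkyne and the carboxyl carbon, and then the alkyne is traced back to a formyl carbon. This turns a benzaldehyde into the arylpropiolic acid in two operations. The forward steps require an organolithium that spares the benzyl and methyl ethers.

4 from 3, 3 from 2, 2 from 1. The bonds cut are C2'–O(methyl), then C2'–Br, then O4'–benzyl. 1 already has the 3',4',5'-oxygens with the 4'-oxygen distinguished as a phenol, and its two free ring positions are equivalent. The forward steps require clean monobromination and a copper-mediated substitution that tolerates the neighbouring aldehyde.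

## Other disconnections considered

Alternative 1: The cut is through C1'–C2 and C2–C3, so that C2 comes from carbon monoxide.
- Forward step: the aryl iodide 2-(benzyloxy)-5-iodo-1,3,4-trimethoxybenzene A2, CO and the enolate of 1-[2,6-bis(benzyloxy)-4-methoxyphenyl]ethan-1-one A3 would be joined by Pd(dba)2/Xantphos and base to the open 1,3-diketone A1. Hydrogenolysis of the three benzyl ethers and acid-induced cyclodehydration would then give 17.
- In its favour: carbonylative α-arylation of aryl methyl ketones is an established reaction type. A1 is the classical flavone precursor and its closure is not in doubt. Ring A of A3 is symmetric about the acyl group, so closure raises no regiochemical question.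
- Against it here: A2 does not lie on the way to 4 and would need its own regioselective iodination of a tetraoxygenated benzene. A3 needs selective 4-O-methylation before double benzylation. Both coupling partners are ortho-substituted, A1 is more acidic than A3 and may be arylated again, and toxic CO must be handled.
- Comparison: on mechanism this alternative is the better founded, since each step has a close model and the chosen key step has none. On structure the chosen plan is stronger, because O5 and O7 are created different instead of being differentiated by protecting-group work. On step economy the two are about equal (roughly ten operations), and the alternative is the more convergent at its coupling.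

Alternative 2: The cut removes C4a–C4, C4–C3 and O1–C2, so that ring C is assembled from three components.
- Forward step: 2-iodo-5-methoxybenzene-1,3-diol A5, CO and the terminal alkyne 2-(benzyloxy)-5-ethynyl-1,3,4-trimethoxybenzene A6 would react under PdCl2(PPh3)2 in Et2NH. Oxidative addition, CO insertion and acyl–alkynyl coupling give an ynone, which the amine closes 6-endo to the flavone A4. Debenzylation would give 17.
- In its favour: A6 is one step from 5 (protonation of 6 in place of carboxylation). A5 is symmetric, so either hydroxyl closes to the same product. The 5-hydroxyl emerges free, and the whole plan needs only about eight steps.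
- Against it here: A5 is an electron-rich, doubly ortho-substituted aryl iodide, slow in oxidative addition and prone to reductive loss of iodine. Direct Sonogashira coupling followed by 5-endo closure competes with CO insertion, and the ynone can close 5-exo instead of 6-endo. A5 itself requires iodination between two hydroxyls in preference to the other ring positions, and CO is needed under pressure.
- Comparison: this alternative is better on step economy and on precedent, and equal at the end-game (one deprotection in each plan). The chosen plan is better only in that the ring-A pattern and the six-membered ring C follow from connectivity and not from a partition among three catalytic pathways, and in that it avoids CO.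

Alternative 3: The cut is at C8a–O1 and C4a–C4, so that ring A enters as an aryne.
- Forward step: CsF would release 3,5-dimethoxybenzyne A9 from 3,5-dimethoxy-2-(trimethylsilyl)phenyl trifluoromethanesulfonate A8. The carboxylate of 7 adds through oxygen to the aryne carbon remote from the flanking methoxy group. The aryl anion formed next to that methoxy group attacks the ester carbonyl, and the four-membered intermediate opens to the phenoxide of the ynone A7. Base-mediated 6-endo closure and BCl3 cleavage of the chelated 5-methyl ether and the benzyl ether would give 17.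
- In its favour: 7 is used as it stands, so steps 1 to 5 are shared. No transition metal and no CO are needed, and the regiochemistry of addition to 3-alkoxyarynes is dependable. The last step is the same kind of chelation-controlled dealkylation as in the chosen plan.
- Against it here: A8 needs three to four steps of its own. The alkyne of 7 may itself react with the aryne, the phenoxide of A7 may add to a second aryne, and the aryl anion may be protonated before acyl transfer. Closure of A7 may go 5-exo.
- Comparison: this alternative is equal on step economy (ten to eleven steps) and equal at the end-game. It is somewhat better on precedent, since insertion of arynes into carboxylic acid C–O bonds is a known reaction type. The chosen plan is better on structure: O5 and O7 arrive as ethyl and methyl ethers, and no pre-functionalised aryne precursor has to be built.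

Key step: step 9

Remark on the chemistry: 9, 11 and 12 are enolised tricarbonyl compounds. 9 is drawn as the trione, 11 as its 4-enol and 12 as its 7-hydroxy tautomer; each drawing stands for the tautomeric mixture. The structures of 13, 16 and 17 were checked against the numbering O1, C2, C3, C4, C4a, C5, O6, C7, C8, C8a and needed no correction. Two handling points are added for 13: it is isolated without contact with water, and it must be free of 12, whose acidic enol would add to 14.

## Route

Step 1
Reactants: 1 syringaldehyde (4-hydroxy-3,5-dimethoxybenzaldehyde)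
Product: 2 4-(benzyloxy)-3,5-dimethoxybenzaldehyde
Conditions: BnBr, K2CO3, DMF, 60 °C
Reagents that add atoms: benzyl bromide, BrCc1ccccc1
Why: Williamson ether synthesis on the phenoxide; the benzyl ether masks O4' through the organolithium, acid chloride and cycloaddition steps and falls to BCl3 at the end.

Step 2
Reactants: 2 4-(benzyloxy)-3,5-dimethoxybenzaldehyde
Product: 3 4-(benzyloxy)-2-bromo-3,5-dimethoxybenzaldehyde
Conditions: NBS, MeCN, rt, dark
Reagents that add atoms: N-bromosuccinimide, BrN1C(=O)CCC1=O
Why: Electrophilic aromatic bromination; the two free ring positions of 2 are equivalent and each is ortho and para to a methoxy group, and the first bromine slows a second substitution. A polar solvent and exclusion of light favour ring bromination over benzylic bromination.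

Step 3
Reactants: 3 4-(benzyloxy)-2-bromo-3,5-dimethoxybenzaldehyde
Product: 4 4-(benzyloxy)-2,3,5-trimethoxybenzaldehyde
Conditions: NaOMe, CuBr (10 mol %), EtOAc (cat.), MeOH–DMF, 90 °C; aq. NH4Cl
Reagents that add atoms: sodium methoxide, [Na+].[O-]C
Why: Copper-catalysed Ullmann-type methoxylation of an aryl bromide, helped by the ortho formyl group; under methoxide the aldehyde is held reversibly as its hemiacetal alkoxide and returns on work-up.

Step 4
Reactants: 4 4-(benzyloxy)-2,3,5-trimethoxybenzaldehyde
Product: 5 2-(benzyloxy)-5-(2,2-dibromoethenyl)-1,3,4-trimethoxybenzene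
Conditions: CBr4, PPh3, DCM, 0 °C
Reagents that add atoms: carbon tetrabromide, BrC(Br)(Br)Br
Why: First stage of the Corey–Fuchs sequence, a Wittig-type olefination by the ylide Ph3P=CBr2 formed in the flask.

Step 5
Reactants: 5 2-(benzyloxy)-5-(2,2-dibromoethenyl)-1,3,4-trimethoxybenzene
Product: 7 3-[4-(benzyloxy)-2,3,5-trimethoxyphenyl]prop-2-ynoic acid, via lithium acetylide 6 (not isolated)
Conditions: n-BuLi (2.2 equiv), THF, −78 °C; CO2 (g), −78 °C to rt; 1 M HCl
Reagents that add atoms: carbon dioxide, O=C=O
Why: Second stage of the Corey–Fuchs sequence: bromine–lithium exchange, Fritsch–Buttenberg–Wiechell rearrangement and deprotonation give acetylide 6, which is carboxylated by CO2. The benzyl and methyl ethers are inert to n-BuLi at −78 °C.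

Step 6
Reactants: 8 acetonedicarboxylic acid (3-oxopentanedioic acid)
Product: 9 oxane-2,4,6-trione (acetonedicarboxylic anhydride)
Conditions: Ac2O, AcOH, 10 °C
Reagents that add atoms: none
Why: Cyclodehydration of a 1,5-diacid to the six-membered anhydride by acyl exchange with acetic anhydride; the product should crystallise from the cold medium, which limits decarboxylation and self-condensation.

Step 7
Reactants: 7 3-[4-(benzyloxy)-2,3,5-trimethoxyphenyl]prop-2-ynoic acid; 9 oxane-2,4,6-trione
Product: 12 2-[4-(benzyloxy)-2,3,5-trimethoxyphenyl]-7-hydroxy-4H,5H-pyrano[4,3-b]pyran-4,5-dione, via acid chloride 10 (not isolated), via acylated anhydride 11 (not isolated)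
Conditions: (COCl)2, DMF (cat.), DCM, 0 °C, evaporate; 9 (1.2 equiv), pyridine, DCM, 0 °C; then DMAP (cat.), rt; cold 1 M HCl
Reagents that add atoms: none
Why: Acid chloride formation, then C-acylation of the enolised cyclic 1,3-dicarbonyl unit of 9 (a known reaction of this anhydride with acyl chlorides and pyridine), then DMAP-promoted 6-endo-dig oxa-Michael addition of the enol oxygen to the ynone, the closure that turns 2-hydroxyaryl ynones into flavones. The two α-carbons of 9 are equivalent, and slow addition of 10 to a slight excess of 9 should limit double acylation.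

Step 8
Reactants: 12 2-[4-(benzyloxy)-2,3,5-trimethoxyphenyl]-7-hydroxy-4H,5H-pyrano[4,3-b]pyran-4,5-dione
Product: 13 2-[4-(benzyloxy)-2,3,5-trimethoxyphenyl]-7-methoxy-4H,5H-pyrano[4,3-b]pyran-4,5-dione
Conditions: Me2SO4 (1.0 equiv), K2CO3, dry acetone, rt; filter, evaporate, crystallise (no aqueous work-up)
Reagents that add atoms: dimethyl sulfate, COS(=O)(=O)OC
Why: O-Alkylation of a strongly acidic, delocalised enolate by a hard electrophile. O7 should carry most of the charge because only that resonance form keeps both pyranone rings conjugated, whereas reaction through O5, O4 or C8 would break the 4-pyranone system. Non-aqueous isolation protects the acylated ketene acetal.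

Step 9
Reactants: 13 2-[4-(benzyloxy)-2,3,5-trimethoxyphenyl]-7-methoxy-4H,5H-pyrano[4,3-b]pyran-4,5-dione; 14 ethoxyacetylene
Product: 16 2-[4-(benzyloxy)-2,3,5-trimethoxyphenyl]-5-ethoxy-7-methoxy-4H-chromen-4-one, via bridged lactone cycloadduct 15 (not isolated)
Conditions: 14 (5 equiv), PhMe, sealed tube, 80 °C
Reagents that add atoms: none
Why: Proposed new method: the 2-pyranone ring of 13 is an electron-poor diene (C4a=C8a–C8=C7) whose LUMO is lowered by the lactone carbonyl C5 and the ketone C4 on C4a, and the closest known reaction type is the inverse-electron-demand Diels–Alder reaction of 3-acyl- or 3-alkoxycarbonyl-2-pyranones with ynamines, ynol ethers and ketene acetals followed by loss of CO2. Bond formation should be strongly asynchronous: the nucleophilic terminal carbon of 14 attacks C7, the δ-position of the dienone and dienoate, and the developing ketene-oxonium carbon is captured by C4a, the α-carbon of the doubly stabilised enolate, so that the ethoxy-bearing carbon becomes C5 and the CH becomes C6. The bridged lactone 15 then loses CO2 (C5 and O6 of 13) by retro-[4+2] cleavage, which is irreversible and leaves the methoxy group on C7. Ring A is therefore closed by an intermolecular [4+2] cycloaddition that forms C4a–C5 and C6–C7 in one operation and is aromatised by cycloreversion; no exo or endo ring-closure rule is involved. The two bridgehead centres of 15 are transient, their relative configuration is fixed by the bicyclic frame, and both vanish on aromatisation, so no stereocentre has to be controlled. The selectivity needed is regiochemical (ethoxy at C5, not C6) and periselective (the 2-pyranone diene, not the C2=C3 enone of ring C); the first is secured by the matched polarisation of 14 and of C7/C4a, the second by the absence of a diene in ring C and the shielding of C2 by ring B. Methylation of O7 beforehand removes the only acidic hydrogen, which would otherwise add to 14, and an excess of 14 in a closed vessel below the temperature of its own retro-ene fragmentation keeps the dienophile available.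

Step 10
Reactants: 16 2-[4-(benzyloxy)-2,3,5-trimethoxyphenyl]-5-ethoxy-7-methoxy-4H-chromen-4-one
Product: 17 5-hydroxy-2-(4-hydroxy-2,3,5-trimethoxyphenyl)-7-methoxy-4H-chromen-4-one
Conditions: BCl3 (5 equiv), C6HMe5, DCM, −78 °C to 0 °C; MeOH, then 1 M HCl
Reagents that add atoms: none
Why: BCl3 cleaves aryl benzyl ethers at low temperature, with pentamethylbenzene trapping the benzyl cation. On warming it cleaves the ether peri to the C4 carbonyl through a six-membered boron chelate, chloride attacking the ethyl carbon. The four non-chelated methyl ethers should survive at 0 °C.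

## Compound list

1 | syringaldehyde (4-hydroxy-3,5-dimethoxybenzaldehyde) | COc1cc(C=O)cc(OC)c1O | starting material
2 | 4-(benzyloxy)-3,5-dimethoxybenzaldehyde | COc1cc(C=O)cc(OC)c1OCc1ccccc1 | intermediate
3 | 4-(benzyloxy)-2-bromo-3,5-dimethoxybenzaldehyde | O=Cc1cc(OC)c(OCc2ccccc2)c(OC)c1Br | intermediate
4 | 4-(benzyloxy)-2,3,5-trimethoxybenzaldehyde | O=Cc1cc(OC)c(OCc2ccccc2)c(OC)c1OC | intermediate
5 | 2-(benzyloxy)-5-(2,2-dibromoethenyl)-1,3,4-trimethoxybenzene | BrC(Br)=Cc1cc(OC)c(OCc2ccccc2)c(OC)c1OC | intermediate
6 | lithium [4-(benzyloxy)-2,3,5-trimethoxyphenyl]acetylide | [Li]C#Cc1cc(OC)c(OCc2ccccc2)c(OC)c1OC | intermediate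
7 | 3-[4-(benzyloxy)-2,3,5-trimethoxyphenyl]prop-2-ynoic acid | OC(=O)C#Cc1cc(OC)c(OCc2ccccc2)c(OC)c1OC | intermediate
8 | acetonedicarboxylic acid (3-oxopentanedioic acid) | OC(=O)CC(=O)CC(=O)O | starting material
9 | oxane-2,4,6-trione (acetonedicarboxylic anhydride) | O=C1CC(=O)OC(=O)C1 | intermediate
10 | 3-[4-(benzyloxy)-2,3,5-trimethoxyphenyl]prop-2-ynoyl chloride | ClC(=O)C#Cc1cc(OC)c(OCc2ccccc2)c(OC)c1OC | intermediate
11 | 5-{3-[4-(benzyloxy)-2,3,5-trimethoxyphenyl]prop-2-ynoyl}-4-hydroxy-2H-pyran-2,6(3H)-dione | O=C1CC(O)=C(C(=O)C#Cc2cc(OC)c(OCc3ccccc3)c(OC)c2OC)C(=O)O1 | intermediate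
12 | 2-[4-(benzyloxy)-2,3,5-trimethoxyphenyl]-7-hydroxy-4H,5H-pyrano[4,3-b]pyran-4,5-dione | OC1=CC2=C(C(=O)C=C(O2)c3cc(OC)c(OCc4ccccc4)c(OC)c3OC)C(=O)O1 | intermediate
13 | 2-[4-(benzyloxy)-2,3,5-trimethoxyphenyl]-7-methoxy-4H,5H-pyrano[4,3-b]pyran-4,5-dione | COC1=CC2=C(C(=O)C=C(O2)c3cc(OC)c(OCc4ccccc4)c(OC)c3OC)C(=O)O1 | intermediate
14 | ethoxyacetylene | CCOC#C | starting material
15 | 2-[4-(benzyloxy)-2,3,5-trimethoxyphenyl]-9-ethoxy-7-methoxy-7H-4a,7-ethenopyrano[4,3-b]pyran-4,5-dione (etheno bridge C9=C10, with C9 bearing ethoxy on C4a and C10 on C7; lactone bridge C5(=O)–O6; racemic, one enantiomer drawn, relative configuration fixed by the cage) | O=C1C=C(c4cc(OC)c(OCc5ccccc5)c(OC)c4OC)OC2=C[C@]3(OC)C=C(OCC)[C@]12C(=O)O3 | intermediate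
16 | 2-[4-(benzyloxy)-2,3,5-trimethoxyphenyl]-5-ethoxy-7-methoxy-4H-chromen-4-one | CCOc1cc(OC)cc2oc(-c3cc(OC)c(OCc4ccccc4)c(OC)c3OC)cc(=O)c12 | intermediate
17 | 5-hydroxy-2-(4-hydroxy-2,3,5-trimethoxyphenyl)-7-methoxy-4H-chromen-4-one | COc1cc(O)c2c(=O)cc(-c3cc(OC)c(O)c(OC)c3OC)oc2c1 | target

## Step count and least certain steps

Total step count: 10. Longest linear sequence: 9 (steps 1 to 5 and 7 to 10); step 6 is a one-step branch.

Step 9 (key step).
- Risk: the two oxygen donors on C7 and C8a may leave the diene too electron-rich to react before 14 fragments thermally. A stepwise addition may also end in a [2+2] adduct across C7=C8, and traces of water may open the acylated ketene acetal.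
- Fallback (known chemistry): sets out from 4 and returns at 17. Claisen–Schmidt condensation of 4 with commercial 1-(2-hydroxy-4,6-dimethoxyphenyl)ethan-1-one (KOH, EtOH, rt) should give the chalcone (2E)-3-[4-(benzyloxy)-2,3,5-trimethoxyphenyl]-1-(2-hydroxy-4,6-dimethoxyphenyl)prop-2-en-1-one F1. Oxidative cyclisation with catalytic I2 in DMSO at 120 °C should give 2-[4-(benzyloxy)-2,3,5-trimethoxyphenyl]-5,7-dimethoxy-4H-chromen-4-one F2. BCl3 with pentamethylbenzene, as in step 10, would then cleave the chelated 5-methyl ether and the benzyl ether to give 17.

Step 7.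
- Risk: O-acylation or double acylation of 9, base-induced self-condensation of 9, acyl transfer within 11 that opens the anhydride, or 5-exo closure in place of 6-endo.
- Fallback: sets out from 10 and returns at 12. C-acylation of the magnesium enolate of commercial di-tert-butyl 3-oxopentanedioate (MgCl2, pyridine, DCM), with closure by DMAP in the same flask, should give tert-butyl 6-[4-(benzyloxy)-2,3,5-trimethoxyphenyl]-2-(2-tert-butoxy-2-oxoethyl)-4-oxo-4H-pyran-3-carboxylate F3. CF3CO2H in DCM at 0 °C would release 6-[4-(benzyloxy)-2,3,5-trimethoxyphenyl]-2-(carboxymethyl)-4-oxo-4H-pyran-3-carboxylic acid F4. Ac2O at rt would close F4 to the anhydride 12.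

Step 8.
- Risk: alkylation at O5 or C8 in competition with O7, and hydrolytic ring opening of the product during isolation.
- Fallback: sets out from 12 and returns at 13. Methanol at rt to 40 °C should open the anhydride at the non-conjugated C7 carbonyl to give 6-[4-(benzyloxy)-2,3,5-trimethoxyphenyl]-2-(2-methoxy-2-oxoethyl)-4-oxo-4H-pyran-3-carboxylic acid F5. Conversion of its acid into the acid chloride ((COCl)2, cat. DMF) and treatment with Et3N should close the ring through the ester enol oxygen, as in the preparation of 3-alkoxyisocoumarins from homophthalic half-esters. This gives 13 with the methoxy group necessarily on C7.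

Step 3.
- Risk: hydride transfer between aldehyde molecules under methoxide, reductive loss of bromine, or slow substitution at the doubly ortho-substituted carbon.
- Fallback: sets out from 3 and returns at 4. Acetalisation with ethylene glycol (TsOH, PhMe, azeotropic removal of water) gives 2-[4-(benzyloxy)-2-bromo-3,5-dimethoxyphenyl]-1,3-dioxolane F6. Bromine–lithium exchange (n-BuLi, THF, −78 °C), borylation with B(OMe)3 and oxidation (H2O2, NaOH) give 3-(benzyloxy)-6-(1,3-dioxolan-2-yl)-2,4-dimethoxyphenol F7. Methylation (MeI, K2CO3, DMF) gives 2-[4-(benzyloxy)-2,3,5-trimethoxyphenyl]-1,3-dioxolane F8, and aqueous HCl in THF returns 4.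

Step 10.
- Risk: incomplete cleavage of the 5-ethyl ether (an ethyl group is attacked by chloride more slowly than a methyl group), or over-cleavage of the 3'- or 5'-methyl ether once the 4'-oxygen is bound to boron.
- Fallback: sets out from 16 and returns at 17 in two orthogonal operations. Hydrogenolysis (H2, 10% Pd/C, EtOAc) removes only the benzyl group and gives 5-ethoxy-2-(4-hydroxy-2,3,5-trimethoxyphenyl)-7-methoxy-4H-chromen-4-one F9. AlCl3 in MeCN then removes only the chelated ethyl group.

## Further compounds

F1 | step 9 | (2E)-3-[4-(benzyloxy)-2,3,5-trimethoxyphenyl]-1-(2-hydroxy-4,6-dimethoxyphenyl)prop-2-en-1-one | COc1cc(O)c(C(=O)/C=C/c2cc(OC)c(OCc3ccccc3)c(OC)c2OC)c(OC)c1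
F2 | step 9 | 2-[4-(benzyloxy)-2,3,5-trimethoxyphenyl]-5,7-dimethoxy-4H-chromen-4-one | COc1cc(OC)c2c(=O)cc(-c3cc(OC)c(OCc4ccccc4)c(OC)c3OC)oc2c1
F3 | step 7 | tert-butyl 6-[4-(benzyloxy)-2,3,5-trimethoxyphenyl]-2-(2-tert-butoxy-2-oxoethyl)-4-oxo-4H-pyran-3-carboxylate | CC(C)(C)OC(=O)CC1=C(C(=O)OC(C)(C)C)C(=O)C=C(O1)c1cc(OC)c(OCc2ccccc2)c(OC)c1OC
F4 | step 7 | 6-[4-(benzyloxy)-2,3,5-trimethoxyphenyl]-2-(carboxymethyl)-4-oxo-4H-pyran-3-carboxylic acid | OC(=O)CC1=C(C(O)=O)C(=O)C=C(O1)c1cc(OC)c(OCc2ccccc2)c(OC)c1OC
F5 | step 8 | 6-[4-(benzyloxy)-2,3,5-trimethoxyphenyl]-2-(2-methoxy-2-oxoethyl)-4-oxo-4H-pyran-3-carboxylic acid | COC(=O)CC1=C(C(O)=O)C(=O)C=C(O1)c1cc(OC)c(OCc2ccccc2)c(OC)c1OC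
F6 | step 3 | 2-[4-(benzyloxy)-2-bromo-3,5-dimethoxyphenyl]-1,3-dioxolane | COc1cc(C2OCCO2)c(Br)c(OC)c1OCc1ccccc1
F7 | step 3 | 3-(benzyloxy)-6-(1,3-dioxolan-2-yl)-2,4-dimethoxyphenol | COc1cc(C2OCCO2)c(O)c(OC)c1OCc1ccccc1
F8 | step 3 | 2-[4-(benzyloxy)-2,3,5-trimethoxyphenyl]-1,3-dioxolane | COc1cc(C2OCCO2)c(OC)c(OC)c1OCc1ccccc1
F9 | step 10 | 5-ethoxy-2-(4-hydroxy-2,3,5-trimethoxyphenyl)-7-methoxy-4H-chromen-4-one | CCOc1cc(OC)cc2oc(-c3cc(OC)c(O)c(OC)c3OC)cc(=O)c12
A1 | alternative 1 | 1-[4-(benzyloxy)-2,3,5-trimethoxyphenyl]-3-[2,6-bis(benzyloxy)-4-methoxyphenyl]propane-1,3-dione | COc1cc(OCc2ccccc2)c(C(=O)CC(=O)c2cc(OC)c(OCc3ccccc3)c(OC)c2OC)c(OCc2ccccc2)c1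
A2 | alternative 1 | 2-(benzyloxy)-5-iodo-1,3,4-trimethoxybenzene | Ic1cc(OC)c(OCc2ccccc2)c(OC)c1OC
A3 | alternative 1 | 1-[2,6-bis(benzyloxy)-4-methoxyphenyl]ethan-1-one | CC(=O)c1c(OCc2ccccc2)cc(OC)cc1OCc1ccccc1
A4 | alternative 2 | 2-[4-(benzyloxy)-2,3,5-trimethoxyphenyl]-5-hydroxy-7-methoxy-4H-chromen-4-one | COc1cc(O)c2c(=O)cc(-c3cc(OC)c(OCc4ccccc4)c(OC)c3OC)oc2c1
A5 | alternative 2 | 2-iodo-5-methoxybenzene-1,3-diol | COc1cc(O)c(I)c(O)c1
A6 | alternative 2 | 2-(benzyloxy)-5-ethynyl-1,3,4-trimethoxybenzene | C#Cc1cc(OC)c(OCc2ccccc2)c(OC)c1OC
A7 | alternative 3 | 3-[4-(benzyloxy)-2,3,5-trimethoxyphenyl]-1-(2-hydroxy-4,6-dimethoxyphenyl)prop-2-yn-1-one | COc1cc(O)c(C(=O)C#Cc2cc(OC)c(OCc3ccccc3)c(OC)c2OC)c(OC)c1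
A8 | alternative 3 | 3,5-dimethoxy-2-(trimethylsilyl)phenyl trifluoromethanesulfonate | COc1cc(OC)c([Si](C)(C)C)c(OS(=O)(=O)C(F)(F)F)c1
A9 | alternative 3 | 3,5-dimethoxybenzyne (1,2-didehydro-3,5-dimethoxybenzene) | COC1=CC(OC)=CC#C1
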